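**Retrosynthetic overview**
1. Target 9 comes from ester 8 by ester reduction, so C9 reaches the alcohol oxidation level last.
2. Ester 8 comes from the racemic, configurationally labile α-aryloxy β-keto ester 7: a ketoreductase-catalysed dynamic kinetic resolution sets C7 and C8 in one step.
3. Keto ester 7 comes from aldol adduct 6 by oxidation; 6 comes from aryloxyacetate 3 and 3,4,5-trimethoxybenzaldehyde 4 (C7–C8 bond).
4. Ester 3 comes from 4-allyl-2,6-dimethoxyphenol 1 and ethyl bromoacetate 2 (C8–O–aryl bond by Williamson etherification).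
5. No ring is formed; both benzene rings are bought intact.

Assumption: comments use neolignan numbering (C7 benzylic carbinol, C8 aryloxy carbon, C9 CH2OH), and the ketoreductase variant with the stated selectivity is picked from a commercial screening panel.

The target is the threo (1R,2R) isomer, that is 7R,8R. In ester 8 the same spatial arrangement is named (2S,3R), because CO2Et outranks the carbinol carbon whereas CH2OH does not.

**Step 1**
Reactants: 1 4-allyl-2,6-dimethoxyphenol; 2 ethyl bromoacetate
Product: 3 ethyl 2-(4-allyl-2,6-dimethoxyphenoxy)acetate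
Conditions: K2CO3 (2 equiv), acetone, reflux
Reagents that add atoms: none
Why: Williamson ether synthesis, in which the phenoxide of 1 displaces bromide from the unhindered, carbonyl-activated primary bromide 2 by SN2 despite the two ortho methoxy groups.

**Step 2**
Reactants: 3 ethyl 2-(4-allyl-2,6-dimethoxyphenoxy)acetate; 4 3,4,5-trimethoxybenzaldehyde
Product: 6 ethyl 2-(4-allyl-2,6-dimethoxyphenoxy)-3-hydroxy-3-(3,4,5-trimethoxyphenyl)propanoate (racemic syn/anti mixture), via lithium ester enolate 5 (not isolated)
Conditions: LiN(iPr)2 (1.1 equiv), THF, −78 °C; then 4, −78 °C; AcOH quench at −78 °C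
Reagents that add atoms: none
Why: Aldol addition of lithium ester enolate 5 to the non-enolisable aldehyde 4 is fast at −78 °C; the two new centres are deliberately left uncontrolled because step 3 erases C3 and makes C2 labile.

**Step 3**
Reactants: 6 ethyl 2-(4-allyl-2,6-dimethoxyphenoxy)-3-hydroxy-3-(3,4,5-trimethoxyphenyl)propanoate
Product: 7 ethyl 2-(4-allyl-2,6-dimethoxyphenoxy)-3-oxo-3-(3,4,5-trimethoxyphenyl)propanoate (racemic, C2 labile)
Conditions: Dess–Martin periodinane (1.2 equiv), CH2Cl2, 0 °C → rt
Reagents that add atoms: none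
Why: Dess–Martin oxidation converts the secondary benzylic alcohol into the aryl ketone under neutral conditions that spare the allyl group, aryl ethers and ester; C3 is no longer a stereocentre and C2 now epimerises freely through the enol.

**Step 4**
Reactants: 7 ethyl 2-(4-allyl-2,6-dimethoxyphenoxy)-3-oxo-3-(3,4,5-trimethoxyphenyl)propanoate
Product: 8 ethyl (2S,3R)-2-(4-allyl-2,6-dimethoxyphenoxy)-3-hydroxy-3-(3,4,5-trimethoxyphenyl)propanoate
Conditions: ketoreductase (NADPH-dependent carbonyl reductase, syn- and 3R-selective panel variant), NADP+ (cat.), iPrOH (15% v/v), KH2PO4/K2HPO4 buffer (0.1 M, pH 7.0), MgSO4 (2 mM), DMSO (10% v/v), 30 °C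
Reagents that add atoms: none
Why: Enzymatic dynamic kinetic resolution (asymmetric biocatalytic ketone reduction): the ketoreductase delivers hydride from NADPH to the Si face of the ketone of (2S)-7 only, while (2R)-7 keeps racemising through its enol at pH 7, so C3 (R) and C2 (S) are fixed together as the first defined stereocentres of the route.

**Step 5**
Reactants: 8 ethyl (2S,3R)-2-(4-allyl-2,6-dimethoxyphenoxy)-3-hydroxy-3-(3,4,5-trimethoxyphenyl)propanoate
Product: 9 (1R,2R)-2-(4-allyl-2,6-dimethoxyphenoxy)-1-(3,4,5-trimethoxyphenyl)propane-1,3-diol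
Conditions: LiAlH4 (2 equiv), THF, 0 °C; then Na2SO4·10H2O
Reagents that add atoms: none
Why: Hydride reduction of the ester to the primary alcohol with LiAlH4 at 0 °C leaves the isolated alkene and both stereocentres untouched (no deprotonation at C2, no retro-aldol at this temperature); the descriptor at the aryloxy carbon changes from S to R only through the CIP ranking.

**Compound list**
1 | 4-allyl-2,6-dimethoxyphenol | C=CCc1cc(OC)c(O)c(OC)c1 | starting material
2 | ethyl bromoacetate | BrCC(=O)OCC | starting material
3 | ethyl 2-(4-allyl-2,6-dimethoxyphenoxy)acetate | C=CCc1cc(OC)c(OCC(=O)OCC)c(OC)c1 | intermediate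
4 | 3,4,5-trimethoxybenzaldehyde | COc1cc(C=O)cc(OC)c1OC | starting material
5 | lithium enolate of 3 (lithium 1-ethoxy-2-(4-allyl-2,6-dimethoxyphenoxy)ethen-1-olate) | C=CCc1cc(OC)c(OC=C([O-])OCC)c(OC)c1.[Li+] | intermediate (not isolated)
6 | ethyl 2-(4-allyl-2,6-dimethoxyphenoxy)-3-hydroxy-3-(3,4,5-trimethoxyphenyl)propanoate, racemic syn/anti mixture | C=CCc1cc(OC)c(OC(C(=O)OCC)C(O)c2cc(OC)c(OC)c(OC)c2)c(OC)c1 | intermediate
7 | ethyl 2-(4-allyl-2,6-dimethoxyphenoxy)-3-oxo-3-(3,4,5-trimethoxyphenyl)propanoate, racemic | C=CCc1cc(OC)c(OC(C(=O)OCC)C(=O)c2cc(OC)c(OC)c(OC)c2)c(OC)c1 | intermediate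
8 | ethyl (2S,3R)-2-(4-allyl-2,6-dimethoxyphenoxy)-3-hydroxy-3-(3,4,5-trimethoxyphenyl)propanoate | C=CCc1cc(OC)c(O[C@H](C(=O)OCC)[C@H](O)c2cc(OC)c(OC)c(OC)c2)c(OC)c1 | intermediate
9 | (1R,2R)-2-(4-allyl-2,6-dimethoxyphenoxy)-1-(3,4,5-trimethoxyphenyl)propane-1,3-diol (threo, 7R,8R) | C=CCc1cc(OC)c(O[C@H](CO)[C@H](O)c2cc(OC)c(OC)c(OC)c2)c(OC)c1 | target

**Step count and risks**
Total step count: 5. Longest linear sequence: 5 steps (1 → 3 → 6 → 7 → 8 → 9).

The three steps most likely to fail:

Step 4 (enzymatic dynamic kinetic resolution). The risk is that no panel enzyme accepts the bulky aryl ketone, or that only anti- or 3S-selective hits are found. The fallback sets out from 7 and comes back at 8. The reduction is moved from biocatalysis to transition-metal transfer hydrogenation under dynamic kinetic resolution, using the divalent ruthenium complex RuCl[(S,S)-TsDPEN](p-cymene) (1 mol %) with HCO2H/Et3N 5:2 in CH2Cl2 at 30 °C. The aryl ketone should be reduced with the same facial sense as acetophenone, which here is named 3R because the side chain outranks the aryl group, and syn is the usual outcome for α-alkoxy aryl β-keto esters. If the antipode forms, the (R,R)-ligand complex is the right one and the (S,S) choice is reversed accordingly. Enantiomeric purity is checked by chiral HPLC and raised by crystallisation if needed. This path makes no new compound (none F0).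

Step 5 (ester reduction). The risk is partial retro-aldol or epimerisation at the metal alkoxide stage, which would erode dr and ee. The fallback sets out from 8 and comes back at 9, capping the benzylic hydroxyl so that no metal alkoxide sits β to the ester during hydride delivery. TBSOTf and 2,6-lutidine in CH2Cl2 at −78 → 0 °C give ethyl (2S,3R)-2-(4-allyl-2,6-dimethoxyphenoxy)-3-(tert-butyldimethylsilyloxy)-3-(3,4,5-trimethoxyphenyl)propanoate F1. iBu2AlH in CH2Cl2 at −78 → 0 °C then gives (2R,3R)-2-(4-allyl-2,6-dimethoxyphenoxy)-3-(tert-butyldimethylsilyloxy)-3-(3,4,5-trimethoxyphenyl)propan-1-ol F2. Bu4NF in THF at 0 °C removes the silyl group and delivers 9.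

Step 3 (oxidation). The risk is further oxidation at the doubly activated C2–H, or loss of the sensitive keto ester on purification. The fallback sets out from 3 and comes back at 7, bypassing 6 and the oxidation. Ester 3 (2 equiv) is converted into enolate 5 with LiN(iPr)2 (2 equiv) in THF at −78 °C and C-acylated with bought 3,4,5-trimethoxybenzoyl chloride F3 (1 equiv) in a crossed Claisen-type acylation. The second equivalent of enolate deprotonates the product, and the regenerated 3 is recovered.

**Further compounds**
F0 | step 4 | none | none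
F1 | step 5 | ethyl (2S,3R)-2-(4-allyl-2,6-dimethoxyphenoxy)-3-(tert-butyldimethylsilyloxy)-3-(3,4,5-trimethoxyphenyl)propanoate | C=CCc1cc(OC)c(O[C@H](C(=O)OCC)[C@H](O[Si](C)(C)C(C)(C)C)c2cc(OC)c(OC)c(OC)c2)c(OC)c1
F2 | step 5 | (2R,3R)-2-(4-allyl-2,6-dimethoxyphenoxy)-3-(tert-butyldimethylsilyloxy)-3-(3,4,5-trimethoxyphenyl)propan-1-ol | C=CCc1cc(OC)c(O[C@H](CO)[C@H](O[Si](C)(C)C(C)(C)C)c2cc(OC)c(OC)c(OC)c2)c(OC)c1
F3 | step 3 | 3,4,5-trimethoxybenzoyl chloride (bought, brought in by the fallback) | COc1cc(C(=O)Cl)cc(OC)c1OC
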